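**Retrosynthetic overview**

- The target comes from its ring A mono-silyl ether by desilylation. That ether comes from an enantioselective palladium-catalysed dearomative prenylation at the methyl-bearing carbon of the still aromatic ring B, which sets the only stereocentre.
- The diarylmethane is cut at the CH2 bridge: an ortho-quinone methide from a ring A Mannich base is joined to 1-(2,4,6-trihydroxy-3-methylphenyl)butan-1-one.
- The strategy rests on ring A, where the hexanoyl-bearing carbon C1 lies between the methoxy carbon C2 and the hydroxy carbon C6. Cutting C1–C(=O) and C6–O together leads to a 3-methoxy-5-benzyloxy aryne and hexanoic acid.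
- The aryne precursor is made from 5-bromovanillin, which already has bromine beside the phenol oxygen (CHO becomes OBn by Baeyer–Villiger oxidation). Electrophilic bromination of 4-benzyloxy-2-methoxyphenol would be expected para to the methoxy group, not beside the hydroxyl.
- Ring order: both six-membered carbocycles are bought as arenes and no ring is closed; ring B is dearomatised in the second-to-last step.

Key step: step 6

Assumption: ring B is written in the enol form of the given SMILES; its other keto–enol tautomers are the same compound, and in this form the quaternary carbon is R (CIP order: ring carbon on the butanoyl side > ring carbon on the benzyl side > prenyl > methyl). MOM = methoxymethyl.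

**Route**

Step 1
Reactants: 1 5-bromovanillin (3-bromo-4-hydroxy-5-methoxybenzaldehyde)
Product: 2 3-bromo-5-methoxy-4-(methoxymethoxy)benzaldehyde
Conditions: MOMCl, iPr2NEt, CH2Cl2, 0 °C to rt
Reagents that add atoms: chloromethyl methyl ether, COCCl
Why: O-alkylation of the acidic phenol gives an acetal that should survive peracid, carbonate and benzylation and can be removed later without touching a benzyl ether or the aryl bromide.

Step 2
Reactants: 2 3-bromo-5-methoxy-4-(methoxymethoxy)benzaldehyde
Product: 4 3-bromo-5-methoxy-4-(methoxymethoxy)phenol, via aryl formate 3 (not isolated)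
Conditions: mCPBA, CH2Cl2, rt; then K2CO3 (cat.), MeOH, rt
Reagents that add atoms: meta-chloroperoxybenzoic acid, OOC(=O)c1cccc(Cl)c1
Why: Baeyer–Villiger oxidation of a benzaldehyde with a para-alkoxy group should proceed by aryl migration to the formate, which methanolysis converts into the phenol at the carbon that carried the aldehyde.

Step 3
Reactants: 4 3-bromo-5-methoxy-4-(methoxymethoxy)phenol
Product: 5 5-(benzyloxy)-1-bromo-3-methoxy-2-(methoxymethoxy)benzene
Conditions: BnBr, K2CO3, DMF, rt
Reagents that add atoms: benzyl bromide, BrCc1ccccc1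
Why: Williamson etherification of the only free phenol puts the benzyl group on the oxygen para to the masked phenol, with no regiochemical choice.

Step 4
Reactants: 5 5-(benzyloxy)-1-bromo-3-methoxy-2-(methoxymethoxy)benzene
Product: 6 4-(benzyloxy)-2-bromo-6-methoxyphenol
Conditions: conc. HCl (cat.), MeOH, 50 °C
Reagents that add atoms: none
Why: Acid-catalysed acetal exchange with methanol removes the MOM group, while the benzyl ether, methyl ether and aryl bromide are stable to dilute methanolic acid.

Step 5
Reactants: 6 4-(benzyloxy)-2-bromo-6-methoxyphenol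
Product: 10 4-(benzyloxy)-2-methoxy-6-(trimethylsilyl)phenyl trifluoromethanesulfonate, via aryl trimethylsilyl ether 7 (not isolated), via aryllithium 8 (not isolated), via lithium 2-silylphenoxide 9 (not isolated)
Conditions: (Me3Si)2NH, THF, 70 °C, then evaporation; n-BuLi, THF, −78 °C; Tf2O, −78 °C to rt
Reagents that add atoms: hexamethyldisilazane, C[Si](C)(C)N[Si](C)(C)C; trifluoromethanesulfonic anhydride, O=S(=O)(OS(=O)(=O)C(F)(F)F)C(F)(F)F
Why: O-silylation, bromine–lithium exchange (faster than any deprotonation at −78 °C), anionic 1,3 O-to-C silyl shift (retro-Brook rearrangement) and O-triflation of the resulting lithium phenoxide form the standard one-flask route from ortho-bromophenols to ortho-silylaryl triflates.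

Step 6
Reactants: 10 4-(benzyloxy)-2-methoxy-6-(trimethylsilyl)phenyl trifluoromethanesulfonate; 11 hexanoic acid
Product: 13 1-[4-(benzyloxy)-2-hydroxy-6-methoxyphenyl]hexan-1-one, via 5-benzyloxy-3-methoxybenzyne 12 (not isolated)
Conditions: CsF (4 equiv), THF, 125 °C, sealed tube
Reagents that add atoms: none
Why: Fluoride attacks silicon and triflate departs to give aryne 12; hexanoate (from 11 and CsF) adds through oxygen to the aryne carbon remote from the methoxy group, the resulting aryl anion attacks the ester carbonyl through a four-membered transition state, and collapse of the tetrahedral intermediate moves the acyl group from oxygen to carbon, so the aryl–C(=O) bond and the aryl–O bond form at the two former aryne carbons. The closest known reaction type is the fluoride-triggered insertion of arynes into the C–O bond of carboxylic acids, which leads to ortho-hydroxyaryl ketones. No ring is closed and no stereocentre is formed. The step needs regiocontrol, which the methoxy group beside the triple bond should secure: the distorted aryne accepts the oxygen nucleophile at the carbon flanked by hydrogen and leaves the carbanion, and hence the acyl group, on the carbon next to the inductively withdrawing C–OMe bond, while the more distant benzyloxy group has little influence. It also needs the acyl shift to outrun protonation of the aryl anion, which the high temperature, the aprotic medium and excess CsF (binding HF as bifluoride) should favour.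

Step 7
Reactants: 13 1-[4-(benzyloxy)-2-hydroxy-6-methoxyphenyl]hexan-1-one
Product: 14 1-(2,4-dihydroxy-6-methoxyphenyl)hexan-1-one
Conditions: H2 (1 atm), Pd/C (10% palladium on carbon), EtOAc, rt
Reagents that add atoms: none
Why: Hydrogenolysis of the aryl benzyl ether should be much faster than reduction of the electron-rich, hydrogen-bonded aryl ketone at one atmosphere in a neutral solvent.

Step 8
Reactants: 14 1-(2,4-dihydroxy-6-methoxyphenyl)hexan-1-one
Product: 15 1-{3-[(dimethylamino)methyl]-2,4-dihydroxy-6-methoxyphenyl}hexan-1-one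
Conditions: 37% aq. CH2O (1.0 equiv), 40% aq. Me2NH (1.1 equiv), EtOH, 0 °C to rt
Reagents that add atoms: formaldehyde, C=O; dimethylamine, CNC
Why: In this phenolic Mannich reaction the iminium ion should attack the ring carbon flanked by both hydroxyls, the most nucleophilic site of 2,4-dihydroxyacylphenones, and one equivalent of reagent limits double aminomethylation.

Step 9
Reactants: 15 1-{3-[(dimethylamino)methyl]-2,4-dihydroxy-6-methoxyphenyl}hexan-1-one
Product: 16 1-{3-[(dimethylamino)methyl]-2-hydroxy-6-methoxy-4-[(triisopropylsilyl)oxy]phenyl}hexan-1-one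
Conditions: iPr3SiCl, imidazole, DMF, rt
Reagents that add atoms: chlorotriisopropylsilane, CC(C)[Si](Cl)(C(C)C)C(C)C
Why: The 2-hydroxyl is held in a hydrogen bond to the ketone, so silylation should occur only at the 4-hydroxyl, which masks the acidic, nucleophilic phenol of ring A before the union and the palladium step.

Step 10
Reactants: 17 2,4,6-trihydroxytoluene; 18 butanoyl chloride
Product: 19 1-(2,4,6-trihydroxy-3-methylphenyl)butan-1-one
Conditions: AlCl3 (3.5 equiv), PhNO2, rt to 50 °C; then ice/aq. HCl
Reagents that add atoms: none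
Why: Friedel–Crafts C-acylation of the phloroglucinol, whose two free ring positions are equivalent, should give a single mono-ketone that is deactivated towards a second acylation.

Step 11
Reactants: 16 1-{3-[(dimethylamino)methyl]-2-hydroxy-6-methoxy-4-[(triisopropylsilyl)oxy]phenyl}hexan-1-one; 19 1-(2,4,6-trihydroxy-3-methylphenyl)butan-1-one
Product: 21 1-{3-[(3-butanoyl-2,4,6-trihydroxy-5-methylphenyl)methyl]-2-hydroxy-6-methoxy-4-[(triisopropylsilyl)oxy]phenyl}hexan-1-one, via ortho-quinone methide 20 (not isolated)
Conditions: 19 (1.2 equiv), 1,4-dioxane, 100 °C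
Reagents that add atoms: none
Why: Retro-Mannich loss of dimethylamine through the free 2-hydroxyl gives ortho-quinone methide 20, and the only unsubstituted ring carbon of 19, flanked by two hydroxyls, should add to its exocyclic methylene (conjugate addition, then rearomatisation of both rings), the classical way to methylene-bridged acylphloroglucinols.

Step 12
Reactants: 21 1-{3-[(3-butanoyl-2,4,6-trihydroxy-5-methylphenyl)methyl]-2-hydroxy-6-methoxy-4-[(triisopropylsilyl)oxy]phenyl}hexan-1-one
Product: 22 (4R)-2-butanoyl-6-({3-hexanoyl-2-hydroxy-4-methoxy-6-[(triisopropylsilyl)oxy]phenyl}methyl)-3,5-dihydroxy-4-methyl-4-(3-methylbut-2-en-1-yl)cyclohexa-2,5-dien-1-one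
Conditions: Pd2(dba)3 (2.5 mol %), DACH-phenyl bisphosphine ligand N,N'-(trans-cyclohexane-1,2-diyl)bis[2-(diphenylphosphanyl)benzamide] (7.5 mol %, whichever enantiomer leads to the 4R product), tert-butyl prenyl carbonate (1.05 equiv), THF, 0 °C to rt
Reagents that add atoms: tert-butyl (3-methylbut-2-en-1-yl) carbonate, CC(C)=CCOC(=O)OC(C)(C)C
Why: Proposed new method: zerovalent palladium ionises the carbonate to an η3-prenyl palladium cation, CO2 and tert-butoxide, which deprotonates the acylphloroglucinol of ring B (far more acidic than the ketone-chelated hydroxyl left on ring A), and the phloroglucinolate should attack the unsubstituted allyl terminus through its less hindered methyl-bearing carbon, the chiral pocket of the ligand choosing one face of the ring and so setting the quaternary centre (O-prenyl ethers would be re-ionised and funnel to the C-alkylated dienone); the closest known reaction types are the racemic Tsuji–Trost dearomative allylation of acylphloroglucinols, the palladium-catalysed asymmetric allylic dearomatisation of naphthols and the ligand-controlled linear prenylation of prochiral oxindole enolates with this ligand family, and the ligand enantiomer with the required sense of induction is chosen by trial.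

Step 13
Reactants: 22 (4R)-2-butanoyl-6-({3-hexanoyl-2-hydroxy-4-methoxy-6-[(triisopropylsilyl)oxy]phenyl}methyl)-3,5-dihydroxy-4-methyl-4-(3-methylbut-2-en-1-yl)cyclohexa-2,5-dien-1-one
Product: 23 (4R)-2-butanoyl-6-[(3-hexanoyl-2,6-dihydroxy-4-methoxyphenyl)methyl]-3,5-dihydroxy-4-methyl-4-(3-methylbut-2-en-1-yl)cyclohexa-2,5-dien-1-one
Conditions: Bu4NF, AcOH (1:1), THF, 0 °C
Reagents that add atoms: none
Why: Fluoride cleavage of the aryl silyl ether under acetic acid buffering should be mild enough to leave the prenyl group, the enolised triketone and the quaternary stereocentre (which bears no hydrogen) untouched.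

**Compound list**

1 | 5-bromovanillin (3-bromo-4-hydroxy-5-methoxybenzaldehyde) | COc1cc(C=O)cc(Br)c1O | starting material
2 | 3-bromo-5-methoxy-4-(methoxymethoxy)benzaldehyde | COCOc1c(OC)cc(C=O)cc1Br | intermediate
3 | 3-bromo-5-methoxy-4-(methoxymethoxy)phenyl formate | COCOc1c(OC)cc(OC=O)cc1Br | intermediate
4 | 3-bromo-5-methoxy-4-(methoxymethoxy)phenol | COCOc1c(OC)cc(O)cc1Br | intermediate
5 | 5-(benzyloxy)-1-bromo-3-methoxy-2-(methoxymethoxy)benzene | COCOc1c(OC)cc(OCc2ccccc2)cc1Br | intermediate
6 | 4-(benzyloxy)-2-bromo-6-methoxyphenol | COc1cc(OCc2ccccc2)cc(Br)c1O | intermediate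
7 | [4-(benzyloxy)-2-bromo-6-methoxyphenoxy]trimethylsilane | COc1cc(OCc2ccccc2)cc(Br)c1O[Si](C)(C)C | intermediate
8 | {5-(benzyloxy)-3-methoxy-2-[(trimethylsilyl)oxy]phenyl}lithium | COc1cc(OCc2ccccc2)cc([Li])c1O[Si](C)(C)C | intermediate
9 | lithium 4-(benzyloxy)-2-methoxy-6-(trimethylsilyl)phenoxide | COc1cc(OCc2ccccc2)cc([Si](C)(C)C)c1[O-].[Li+] | intermediate
10 | 4-(benzyloxy)-2-methoxy-6-(trimethylsilyl)phenyl trifluoromethanesulfonate | COc1cc(OCc2ccccc2)cc([Si](C)(C)C)c1OS(=O)(=O)C(F)(F)F | intermediate
11 | hexanoic acid | CCCCCC(=O)O | starting material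
12 | 5-(benzyloxy)-3-methoxybenzyne (aryne carbons next to C–OMe and next to C–H) | COC1=CC(OCc2ccccc2)=CC#C1 | intermediate
13 | 1-[4-(benzyloxy)-2-hydroxy-6-methoxyphenyl]hexan-1-one | CCCCCC(=O)c1c(OC)cc(OCc2ccccc2)cc1O | intermediate
14 | 1-(2,4-dihydroxy-6-methoxyphenyl)hexan-1-one | CCCCCC(=O)c1c(OC)cc(O)cc1O | intermediate
15 | 1-{3-[(dimethylamino)methyl]-2,4-dihydroxy-6-methoxyphenyl}hexan-1-one | CCCCCC(=O)c1c(OC)cc(O)c(CN(C)C)c1O | intermediate
16 | 1-{3-[(dimethylamino)methyl]-2-hydroxy-6-methoxy-4-[(triisopropylsilyl)oxy]phenyl}hexan-1-one | CCCCCC(=O)c1c(OC)cc(O[Si](C(C)C)(C(C)C)C(C)C)c(CN(C)C)c1O | intermediate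
17 | 2,4,6-trihydroxytoluene (2-methylbenzene-1,3,5-triol) | Cc1c(O)cc(O)cc1O | starting material
18 | butanoyl chloride | CCCC(=O)Cl | starting material
19 | 1-(2,4,6-trihydroxy-3-methylphenyl)butan-1-one | CCCC(=O)c1c(O)cc(O)c(C)c1O | intermediate
20 | 2-hexanoyl-3-methoxy-6-methylidene-5-[(triisopropylsilyl)oxy]cyclohexa-2,4-dien-1-one | CCCCCC(=O)C1=C(OC)C=C(O[Si](C(C)C)(C(C)C)C(C)C)C(=C)C1=O | intermediate
21 | 1-{3-[(3-butanoyl-2,4,6-trihydroxy-5-methylphenyl)methyl]-2-hydroxy-6-methoxy-4-[(triisopropylsilyl)oxy]phenyl}hexan-1-one | CCCCCC(=O)c1c(OC)cc(O[Si](C(C)C)(C(C)C)C(C)C)c(Cc2c(O)c(C)c(O)c(C(=O)CCC)c2O)c1O | intermediate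
22 | (4R)-2-butanoyl-6-({3-hexanoyl-2-hydroxy-4-methoxy-6-[(triisopropylsilyl)oxy]phenyl}methyl)-3,5-dihydroxy-4-methyl-4-(3-methylbut-2-en-1-yl)cyclohexa-2,5-dien-1-one | CCCCCC(=O)c1c(OC)cc(O[Si](C(C)C)(C(C)C)C(C)C)c(CC2=C(O)[C@@](C)(CC=C(C)C)C(O)=C(C(=O)CCC)C2=O)c1O | intermediate
23 | (4R)-2-butanoyl-6-[(3-hexanoyl-2,6-dihydroxy-4-methoxyphenyl)methyl]-3,5-dihydroxy-4-methyl-4-(3-methylbut-2-en-1-yl)cyclohexa-2,5-dien-1-one | CCCCCC(=O)c1c(OC)cc(O)c(CC2=C(O)[C@@](C)(CC=C(C)C)C(O)=C(C(=O)CCC)C2=O)c1O | target

**Step count**

Total step count: 13. Longest linear sequence: 12 steps (steps 1–9 and 11–13, from 5-bromovanillin); step 10 is a one-step side branch.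

**Steps most likely to fail**

1. Step 12. The facial selectivity at the methyl-bearing carbon may be poor, and the allyl–palladium cation may instead be captured at the benzyl-bearing ring carbon or at oxygen. The fallback uses known chemistry and sets out from 21. Compound 21 is converted into its lithium salt with LiN(SiMe3)2 in THF at −78 °C and alkylated with prenyl bromide at 0 °C, the classical base-mediated dearomative C-prenylation of acylphloroglucinols, to give racemic 2-butanoyl-6-({3-hexanoyl-2-hydroxy-4-methoxy-6-[(triisopropylsilyl)oxy]phenyl}methyl)-3,5-dihydroxy-4-methyl-4-(3-methylbut-2-en-1-yl)cyclohexa-2,5-dien-1-one F1. The enantiomers are separated by preparative HPLC on a chiral stationary phase; the (4S) enantiomer F2 is set aside, and the (4R) enantiomer is 22, where the route resumes.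

2. Step 6. The aryl anion may be protonated before the acyl shift, which would stop at the aryl ester; the product phenoxide may be arylated by a second aryne; or regiocontrol may erode. The fallback sets out from 11 and makes steps 1–7 unnecessary. Hexanoic acid is converted with oxalyl chloride and catalytic DMF into hexanoyl chloride F3, which acylates commercial 5-methoxyresorcinol F4 under AlCl3 in PhNO2 (Friedel–Crafts acylation). The isomer acylated between the two hydroxyls, 1-(2,6-dihydroxy-4-methoxyphenyl)hexan-1-one F5, is removed by chromatography, and the other isomer is 14, where the route resumes.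

3. Step 11. Thermal loss of dimethylamine may be slow, the quinone methide may be captured at a phenol oxygen of 19, or the silyl group may be lost on prolonged heating. The fallback sets out from 16. N-Methylation with MeI in MeCN at rt gives {3-hexanoyl-2-hydroxy-4-methoxy-6-[(triisopropylsilyl)oxy]benzyl}trimethylammonium iodide F6. With NaHCO3 in MeCN/THF at rt and in the presence of 19, the phenoxide expels trimethylamine and releases the same quinone methide 20 at room temperature, which 19 traps to give 21, where the route resumes.

**Further compounds**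

F1 | step 12 | racemic 2-butanoyl-6-({3-hexanoyl-2-hydroxy-4-methoxy-6-[(triisopropylsilyl)oxy]phenyl}methyl)-3,5-dihydroxy-4-methyl-4-(3-methylbut-2-en-1-yl)cyclohexa-2,5-dien-1-one | CCCCCC(=O)c1c(OC)cc(O[Si](C(C)C)(C(C)C)C(C)C)c(CC2=C(O)C(C)(CC=C(C)C)C(O)=C(C(=O)CCC)C2=O)c1O
F2 | step 12 | (4S)-2-butanoyl-6-({3-hexanoyl-2-hydroxy-4-methoxy-6-[(triisopropylsilyl)oxy]phenyl}methyl)-3,5-dihydroxy-4-methyl-4-(3-methylbut-2-en-1-yl)cyclohexa-2,5-dien-1-one | CCCCCC(=O)c1c(OC)cc(O[Si](C(C)C)(C(C)C)C(C)C)c(CC2=C(O)[C@](C)(CC=C(C)C)C(O)=C(C(=O)CCC)C2=O)c1O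
F3 | step 6 | hexanoyl chloride | CCCCCC(=O)Cl
F4 | step 6 | 5-methoxyresorcinol (5-methoxybenzene-1,3-diol) | COc1cc(O)cc(O)c1
F5 | step 6 | 1-(2,6-dihydroxy-4-methoxyphenyl)hexan-1-one | CCCCCC(=O)c1c(O)cc(OC)cc1O
F6 | step 11 | {3-hexanoyl-2-hydroxy-4-methoxy-6-[(triisopropylsilyl)oxy]benzyl}trimethylammonium iodide | CCCCCC(=O)c1c(OC)cc(O[Si](C(C)C)(C(C)C)C(C)C)c(C[N+](C)(C)C)c1O.[I-]
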